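**Retrosynthetic overview**

1. The strategy rests on oxolane C4, the fully substituted carbon that carries the OH and the CH2–aryl group next to ring C5H2–O1. With C5 written as a carbonyl, ring O1–C2–C3–C4–C5 is a γ-butyrolactone and C4 is its α-carbon, so both exocyclic bonds at C4 unravel to an α-methylene lactone.
2. Target 18 ⇐ di-O-benzyl diol 16 (acetylation, hydrogenolysis) ⇐ oxolane 15 ⇐ α-hydroxy lactone 13 (lactone C=O reduced to CH2).
3. 13 ⇐ α-methylene lactone 7 + aryl Grignard 11/CuI + N-sulfonyloxaziridine 10: aryl goes to the exocyclic CH2, oxygen to the α-carbon.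
4. 7 ⇐ 3-(bromomethyl)furan-2(5H)-one 2 + aldehyde 3 by chromium-catalysed asymmetric anti-allylation and translactonization. This step 2 forms the only ring, the lactone that later becomes the oxolane, and sets oxolane C2 and C3.

Key step: step 5

Remark: Ar = 4-(benzyloxy)-3-methoxyphenyl; lactone locants are used for 4–7 and 12–14 (lactone C3, C4, C5 = oxolane C4, C3, C2 of the target).
Assumption: the sense of induction in step 2 is fixed by the ligand antipode; the antipode that gives Si-face addition to 3 is meant, and this is to be checked on 6 through its MTPA esters in the first run.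

Step 1
Reactants: 1 3-methylideneoxolan-2-one (α-methylene-γ-butyrolactone)
Product: 2 3-(bromomethyl)furan-2(5H)-one
Conditions: NBS (1.0 equiv), AIBN (5 mol %), PhCF3, 85 °C
Reagents that add atoms: N-bromosuccinimide, O=C1CCC(=O)N1Br
Why: Wohl–Ziegler allylic bromination: abstraction of a ring C4 hydrogen gives an allyl radical that should take bromine at the exocyclic terminus, moving the double bond into the ring and into conjugation as methylenecycloalkanes do, and either allylic bromide isomer would give the same allylchromium reagent in step 2.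

Step 2
Reactants: 2 3-(bromomethyl)furan-2(5H)-one (1.5 equiv); 3 4-(benzyloxy)-3-methoxybenzaldehyde
Product: 6 (4R,5S)-5-Ar-4-(hydroxymethyl)-3-methylideneoxolan-2-one, via trimethylsilyl ether 4 (not isolated), via hydroxy lactone 5 (not isolated)
Conditions: CrCl2 (10 mol %), enantiopure 1,8-bis(4-isopropyl-4,5-dihydrooxazol-2-yl)-3,6-diphenyl-9H-carbazole (12 mol %), i-Pr2NEt (30 mol %), Mn powder (2 equiv), Me3SiCl (1.5 equiv), THF, rt; then Bu4NF (1.2 equiv), THF, 0 °C
Reagents that add atoms: none
Why: Nozaki–Hiyama allylation run catalytically in chromium: divalent chromium (regenerated by Mn) turns 2 into an allyl trivalent-chromium species whose γ-substituent is held trans to the CH2–Cr carbon by the ring (an open-chain (Z)-2-(bromomethyl)enoate would hold it cis and lean to the syn adduct), so the closed chair transition state should give the anti adduct while the tridentate ligand selects the Si face of 3 (S carbinol centre, hence R at lactone C4), and once fluoride removes the silyl group the alkoxide of 5 attacks the lactone carbonyl (5-exo-trig acyl transfer) to give the more substituted trans-4,5-disubstituted lactone 6.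

Step 3
Reactants: 6 (4R,5S)-5-Ar-4-(hydroxymethyl)-3-methylideneoxolan-2-one
Product: 7 (4R,5S)-5-Ar-4-{[(tert-butyldimethylsilyl)oxy]methyl}-3-methylideneoxolan-2-one
Conditions: TBSOTf, 2,6-lutidine, CH2Cl2, −78 °C
Reagents that add atoms: tert-butyldimethylsilyl trifluoromethanesulfonate, CC(C)(C)[Si](C)(C)OS(=O)(=O)C(F)(F)F
Why: Silylation of the primary alcohol with a silyl triflate and a hindered, non-nucleophilic base should be fast at low temperature and avoids amine addition to the α-methylene lactone.

Step 4
Reactants: 8 4-bromo-2-methoxyphenol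
Product: 9 1-(benzyloxy)-4-bromo-2-methoxybenzene
Conditions: BnBr, K2CO3, DMF, rt
Reagents that add atoms: benzyl bromide, BrCc1ccccc1
Why: Williamson ether synthesis on a phenoxide with a primary benzylic bromide.

Step 5
Reactants: 7 (4R,5S)-5-Ar-4-{[(tert-butyldimethylsilyl)oxy]methyl}-3-methylideneoxolan-2-one; 9 1-(benzyloxy)-4-bromo-2-methoxybenzene; 10 3-phenyl-2-(phenylsulfonyl)oxaziridine (racemic)
Product: 13 (3S,4R,5S)-5-Ar-3-(Ar-methyl)-4-{[(tert-butyldimethylsilyl)oxy]methyl}-3-hydroxyoxolan-2-one, via aryl Grignard reagent 11 (not isolated), via magnesium enolate 12 (not isolated)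
Conditions: 9, Mg turnings, THF, 45 °C; then 11 (1.3 equiv), CuI (20 mol %), THF, −40 °C, slow addition of 7; then 10 (2.5 equiv), THF, −78 → −20 °C
Reagents that add atoms: 3-phenyl-2-(phenylsulfonyl)oxaziridine (10), O=S(=O)(c1ccccc1)N1OC1c1ccccc1
Why: Transmetalation of 11 to copper gives an arylcopper species that adds 1,4 to the unhindered exocyclic CH2 of 7, forming the CH2–aryl bond and leaving the bromomagnesium lactone enolate 12, which has no β-leaving group and should persist at low temperature; its α-carbon then attacks the oxaziridine oxygen of 10 in an SN2-type displacement at oxygen that expels N-benzylidenebenzenesulfonamide and forms the C3–O bond. The closest known reaction types are organocopper conjugate addition to α-methylene-γ-butyrolactones with electrophilic trapping of the enolate, and N-sulfonyloxaziridine hydroxylation of lactone enolates to tertiary α-hydroxy lactones. No ring is closed: the lactone ring of 7 is carried through unchanged and later becomes the oxolane. The one new stereocentre, C3, is set in the oxygen-transfer event by the adjacent C4 silyloxymethyl group, which shields the enolate face syn to it, so oxygen should enter anti (hydroxyl trans and benzyl cis to the C4 side chain) even though that is the face of the more remote C5 aryl group. The step needs 1,4- over 1,2-addition, which copper catalysis, low temperature and the exposed terminal acceptor should secure, and it needs the enolate to meet the oxidant before it meets unreacted 7, which slow addition of 7 to a slight excess of the aryl metal should secure; the excess of 10 covers the aryl metal that remains.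

Step 6
Reactants: 13 (3S,4R,5S)-5-Ar-3-(Ar-methyl)-4-{[(tert-butyldimethylsilyl)oxy]methyl}-3-hydroxyoxolan-2-one
Product: 14 (3S,4R,5S)-5-Ar-3-(Ar-methyl)-4-{[(tert-butyldimethylsilyl)oxy]methyl}oxolane-2,3-diol (mixture at C2)
Conditions: i-Bu2AlH (2.5 equiv), CH2Cl2, −78 °C
Reagents that add atoms: none
Why: Partial reduction of a lactone at −78 °C: one equivalent is consumed by the tertiary hydroxyl, and the resulting aluminium alkoxide should chelate and hold the tetrahedral intermediate so that the lactol is released only on work-up, with silyl and benzyl ethers untouched.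

Step 7
Reactants: 14 (3S,4R,5S)-5-Ar-3-(Ar-methyl)-4-{[(tert-butyldimethylsilyl)oxy]methyl}oxolane-2,3-diol
Product: 15 (3S,4R,5S)-5-Ar-3-(Ar-methyl)-4-{[(tert-butyldimethylsilyl)oxy]methyl}oxolan-3-ol
Conditions: Et3SiH (5 equiv), BF3·OEt2 (2 equiv), CH2Cl2, −78 → −40 °C; aq. NaHCO3
Reagents that add atoms: none
Why: Ionic hydrogenation of a lactol: BF3 ionizes the anomeric hydroxyl to an oxocarbenium ion that the silane already present reduces to CH2 (no stereocentre is made), and the low temperature is chosen to keep the benzylic C5–O bond from ionizing.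

Step 8
Reactants: 15 (3S,4R,5S)-5-Ar-3-(Ar-methyl)-4-{[(tert-butyldimethylsilyl)oxy]methyl}oxolan-3-ol
Product: 16 (3S,4R,5S)-5-Ar-3-(Ar-methyl)-4-(hydroxymethyl)oxolan-3-ol
Conditions: Bu4NF, THF, 0 °C → rt
Reagents that add atoms: none
Why: Fluoride cleavage of the primary silyl ether under non-acidic conditions, which the acid-sensitive 2-aryloxolane should tolerate.

Step 9
Reactants: 16 (3S,4R,5S)-5-Ar-3-(Ar-methyl)-4-(hydroxymethyl)oxolan-3-ol
Product: 17 [(2S,3R,4S)-2-Ar-4-(Ar-methyl)-4-hydroxyoxolan-3-yl]methyl acetate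
Conditions: Ac2O (1.2 equiv), pyridine, 0 °C → rt
Reagents that add atoms: acetic anhydride, CC(=O)OC(C)=O
Why: Chemoselective acylation: the primary hydroxyl should be acetylated while the tertiary hydroxyl does not react without an acyl-transfer catalyst, and both phenols are still benzylated.

Step 10
Reactants: 17 [(2S,3R,4S)-2-Ar-4-(Ar-methyl)-4-hydroxyoxolan-3-yl]methyl acetate
Product: 18 [(2S,3R,4S)-4-hydroxy-2-(4-hydroxy-3-methoxyphenyl)-4-[(4-hydroxy-3-methoxyphenyl)methyl]oxolan-3-yl]methyl acetate (olivil monoacetate)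
Conditions: H2 (1 atm), Pd/C, EtOAc, rt
Reagents that add atoms: none
Why: Hydrogenolysis of the two aryl benzyl ethers under neutral conditions, where the ring benzylic C–O bond should react much more slowly and the acetate and tertiary alcohol are inert; acid is avoided because it would invite Friedel–Crafts closure of the second aryl ring onto C2.

**Compound list**

1 | 3-methylideneoxolan-2-one (α-methylene-γ-butyrolactone) | C=C1CCOC1=O | starting material
2 | 3-(bromomethyl)furan-2(5H)-one | O=C1OCC=C1CBr | intermediate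
3 | 4-(benzyloxy)-3-methoxybenzaldehyde | COc1cc(C=O)ccc1OCc1ccccc1 | starting material
4 | (4R)-4-{(S)-[4-(benzyloxy)-3-methoxyphenyl][(trimethylsilyl)oxy]methyl}-3-methylideneoxolan-2-one | C=C1C(=O)OC[C@@H]1[C@H](O[Si](C)(C)C)c1ccc(OCc2ccccc2)c(OC)c1 | intermediate
5 | (4R)-4-{(S)-[4-(benzyloxy)-3-methoxyphenyl](hydroxy)methyl}-3-methylideneoxolan-2-one | C=C1C(=O)OC[C@@H]1[C@H](O)c1ccc(OCc2ccccc2)c(OC)c1 | intermediate
6 | (4R,5S)-5-[4-(benzyloxy)-3-methoxyphenyl]-4-(hydroxymethyl)-3-methylideneoxolan-2-one | C=C1C(=O)O[C@H](c2ccc(OCc3ccccc3)c(OC)c2)[C@H]1CO | intermediate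
7 | (4R,5S)-5-[4-(benzyloxy)-3-methoxyphenyl]-4-{[(tert-butyldimethylsilyl)oxy]methyl}-3-methylideneoxolan-2-one | C=C1C(=O)O[C@H](c2ccc(OCc3ccccc3)c(OC)c2)[C@H]1CO[Si](C)(C)C(C)(C)C | intermediate
8 | 4-bromo-2-methoxyphenol | COc1cc(Br)ccc1O | starting material
9 | 1-(benzyloxy)-4-bromo-2-methoxybenzene | COc1cc(Br)ccc1OCc1ccccc1 | intermediate
10 | 3-phenyl-2-(phenylsulfonyl)oxaziridine (racemic) | O=S(=O)(c1ccccc1)N1OC1c1ccccc1 | starting material
11 | [4-(benzyloxy)-3-methoxyphenyl]magnesium bromide | COc1cc([Mg]Br)ccc1OCc1ccccc1 | intermediate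
12 | bromomagnesium enolate of (4R,5S)-5-Ar-3-(Ar-methyl)-4-{[(tert-butyldimethylsilyl)oxy]methyl}oxolan-2-one | COc1cc(CC2=C(O[Mg]Br)O[C@H](c3ccc(OCc4ccccc4)c(OC)c3)[C@H]2CO[Si](C)(C)C(C)(C)C)ccc1OCc1ccccc1 | intermediate
13 | (3S,4R,5S)-5-[4-(benzyloxy)-3-methoxyphenyl]-3-{[4-(benzyloxy)-3-methoxyphenyl]methyl}-4-{[(tert-butyldimethylsilyl)oxy]methyl}-3-hydroxyoxolan-2-one | COc1cc(C[C@@]2(O)C(=O)O[C@H](c3ccc(OCc4ccccc4)c(OC)c3)[C@H]2CO[Si](C)(C)C(C)(C)C)ccc1OCc1ccccc1 | intermediate
14 | (3S,4R,5S)-5-[4-(benzyloxy)-3-methoxyphenyl]-3-{[4-(benzyloxy)-3-methoxyphenyl]methyl}-4-{[(tert-butyldimethylsilyl)oxy]methyl}oxolane-2,3-diol (both C2 anomers) | COc1cc(C[C@@]2(O)C(O)O[C@H](c3ccc(OCc4ccccc4)c(OC)c3)[C@H]2CO[Si](C)(C)C(C)(C)C)ccc1OCc1ccccc1 | intermediate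
15 | (3S,4R,5S)-5-[4-(benzyloxy)-3-methoxyphenyl]-3-{[4-(benzyloxy)-3-methoxyphenyl]methyl}-4-{[(tert-butyldimethylsilyl)oxy]methyl}oxolan-3-ol | COc1cc(C[C@@]2(O)CO[C@H](c3ccc(OCc4ccccc4)c(OC)c3)[C@H]2CO[Si](C)(C)C(C)(C)C)ccc1OCc1ccccc1 | intermediate
16 | (3S,4R,5S)-5-[4-(benzyloxy)-3-methoxyphenyl]-3-{[4-(benzyloxy)-3-methoxyphenyl]methyl}-4-(hydroxymethyl)oxolan-3-ol | COc1cc(C[C@@]2(O)CO[C@H](c3ccc(OCc4ccccc4)c(OC)c3)[C@H]2CO)ccc1OCc1ccccc1 | intermediate
17 | [(2S,3R,4S)-2-[4-(benzyloxy)-3-methoxyphenyl]-4-{[4-(benzyloxy)-3-methoxyphenyl]methyl}-4-hydroxyoxolan-3-yl]methyl acetate | COc1cc(C[C@@]2(O)CO[C@H](c3ccc(OCc4ccccc4)c(OC)c3)[C@H]2COC(C)=O)ccc1OCc1ccccc1 | intermediate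
18 | [(2S,3R,4S)-4-hydroxy-2-(4-hydroxy-3-methoxyphenyl)-4-[(4-hydroxy-3-methoxyphenyl)methyl]oxolan-3-yl]methyl acetate (olivil monoacetate) | COc1cc(C[C@@]2(O)CO[C@H](c3ccc(O)c(OC)c3)[C@H]2COC(C)=O)ccc1O | target

**Step count**

Total: 10 steps. Longest linear sequence: 9 steps (steps 1, 2, 3, 5, 6, 7, 8, 9, 10, from 1 to 18); step 4 is a one-step side branch.

**Steps most likely to fail**

Step 5. Oxygen transfer to the magnesium enolate may be slow, so that the enolate is protonated or adds to the sulfonimine by-product, and the face selectivity of the oxidation may be insufficient. The fallback separates the two bond formations and sets out from 7. Copper-catalysed addition of 11 with a proton quench should give (4R,5S)-5-[4-(benzyloxy)-3-methoxyphenyl]-3-{[4-(benzyloxy)-3-methoxyphenyl]methyl}-4-{[(tert-butyldimethylsilyl)oxy]methyl}oxolan-2-one F1 as a mixture of C3 epimers, both of which give the same enolate. Deprotonation with KN(SiMe3)2 in THF at −78 °C then gives the more reactive potassium enolate, which is oxidized with 10 to return to the route at 13. An enantiopure (camphorsulfonyl)oxaziridine could replace 10 there if reagent control of the face is needed.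

Step 7. The Lewis acid may ionize the benzylic C5–O bond instead of the lactol, leading to reductive ring opening, epimerization at C5 or Friedel–Crafts closure onto the other aryl ring. The fallback sets out from 13 and forms the ether ring by a different bond. Reduction with LiAlH4 in THF should give (2S,3R,4S)-4-[4-(benzyloxy)-3-methoxyphenyl]-2-{[4-(benzyloxy)-3-methoxyphenyl]methyl}-3-{[(tert-butyldimethylsilyl)oxy]methyl}butane-1,2,4-triol F2. A catalytic amount of camphorsulfonic acid in CH2Cl2 at 0 °C should then ionize the benzylic alcohol, and the primary hydroxyl captures the cation in a 5-exo closure with the aryl group trans to the neighbouring side chain. This returns to the route at 15, with no hydride source present to intercept the cation.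

Step 2. The catalyst may give insufficient enantioselectivity with this bromide. The fallback sets out from 2 and 3 and replaces asymmetric catalysis by racemic synthesis and resolution. A Barbier allylation with Zn dust in THF/aq. NH4Cl should give the racemic anti adduct, that is 5 together with its mirror image (4S)-4-{(R)-[4-(benzyloxy)-3-methoxyphenyl](hydroxy)methyl}-3-methylideneoxolan-2-one F3. Base-catalysed translactonization then gives the racemic trans lactone, that is 6 together with (4S,5R)-5-[4-(benzyloxy)-3-methoxyphenyl]-4-(hydroxymethyl)-3-methylideneoxolan-2-one F4. Preparative chromatography on a chiral stationary phase should separate the two and return to the route at 6.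

**Further compounds**

F1 | step 5 | (4R,5S)-5-[4-(benzyloxy)-3-methoxyphenyl]-3-{[4-(benzyloxy)-3-methoxyphenyl]methyl}-4-{[(tert-butyldimethylsilyl)oxy]methyl}oxolan-2-one (C3 epimers) | COc1cc(CC2C(=O)O[C@H](c3ccc(OCc4ccccc4)c(OC)c3)[C@H]2CO[Si](C)(C)C(C)(C)C)ccc1OCc1ccccc1
F2 | step 7 | (2S,3R,4S)-4-[4-(benzyloxy)-3-methoxyphenyl]-2-{[4-(benzyloxy)-3-methoxyphenyl]methyl}-3-{[(tert-butyldimethylsilyl)oxy]methyl}butane-1,2,4-triol | COc1cc(C[C@@](O)(CO)[C@H](CO[Si](C)(C)C(C)(C)C)[C@H](O)c2ccc(OCc3ccccc3)c(OC)c2)ccc1OCc1ccccc1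
F3 | step 2 | (4S)-4-{(R)-[4-(benzyloxy)-3-methoxyphenyl](hydroxy)methyl}-3-methylideneoxolan-2-one | C=C1C(=O)OC[C@H]1[C@@H](O)c1ccc(OCc2ccccc2)c(OC)c1
F4 | step 2 | (4S,5R)-5-[4-(benzyloxy)-3-methoxyphenyl]-4-(hydroxymethyl)-3-methylideneoxolan-2-one | C=C1C(=O)O[C@@H](c2ccc(OCc3ccccc3)c(OC)c2)[C@@H]1CO
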